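## Structural features

The target, 6-hydroxy-5-[4-hydroxy-2-methoxy-6-(methoxymethyl)benzyl]-8-methoxy-3-methyl-1H-isochromen-1-one (C21H22O7), is an achiral diarylmethane. C5 of a 3-methylisocoumarin is joined through one CH2 to carbon A1 of a phenolic benzene ring (ring A). Ring A is 1,2,3,5-tetrasubstituted: the bridge at A1 is flanked by the methoxymethyl group at A2 and the methoxy group at A6, and the free hydroxyl sits at A4, para to the bridge. The isocoumarin carries a hydroxyl at C6 (ortho to the bridge), a methoxy group at C8 (peri to the lactone carbonyl), hydrogen at C7 and C4, and the methyl group at C3. There is no stereocentre, so every selectivity question is regiochemical. The fragile parts are the enol lactone (opened by alkoxides and amines, C3=C4 reducible), the benzylic methyl ether on ring A (hydrogenolysis, strong Lewis acids), the C8 methoxy group (cleaved by boron halides because of the neighbouring carbonyl) and the electron-rich diarylmethane with its two phenols (oxidation, acid-mediated benzyl transfer). The real difficulty is twofold: the bridge carbon is bonded to an arene carbon with two ortho substituents on one side and to a carbon between an oxygen-bearing position and the ring fusion on the other, and each ring holds one O-methyl and one free O–H that must end up on the right oxygen. The key step exploits the fact that an A6 methoxy, an A4 hydroxyl and carbon substituents at A1 and A2 are exactly what a ketene-acetal/silyl-enol-ether diene (A6–A5–A4–A3) delivers to an alkynyl ketone (A1, A2) whose carbonyl carbon becomes the bridge.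

## Logic of the disconnections

20 to 19: the two O–CH2Ph bonds at A4–O and C6–O are cut. Both phenols have to be masked during pyranone formation, which uses an acetylating enol ester and a copper oxidant, and one common group allows a single final unmasking. The demand on the forward step is a debenzylation that leaves the C3=C4 enol lactone and the benzylic C–OMe bond alone.

19 to 17 and 18: the pyranone is cut at C4a–C4 and O2–C3. This turns the isocoumarin into a plain benzoic acid whose only free ortho position is C4a, plus a three-carbon enol ester that stands in for propyne. The forward step must metalate a C–H bond next to the bulky C5 benzyl group, insert the alkene with its CH2 end on the arene so that the methyl group lands at C3, and use an oxidant the electron-rich rings tolerate.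

17 to 16 to 15: functional-group changes only, namely the ester C–OMe bond (hydrolysis) and the A4 O–benzyl bond. They expose the acid as directing group and cap the phenol that the key step leaves free. The demand is ordinary: hydrolysis of a hindered, electron-rich benzoate without touching the ethers.

15 to 13: the bridge CH2 is traced back to a C=O. The ketone is what activates the alkyne for the cycloaddition, and with an A4 hydroxyl para to it and alkoxy groups on both rings it is the kind of diaryl ketone that ionic reduction removes cleanly. The forward step must take the carbonyl down by two levels without harming the methyl ester, the aryl benzyl ether or the CH2OMe group.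

13 to 6 and 10: ring A is cut at A6–A1 and A3–A2. This is the strategic cut. It removes a whole ring with its differentiated oxygens and both ortho substituents of the bridge, and leaves an alkynyl ketone and a four-carbon diene. The demand is one regiochemical sense of addition, followed by loss of methanol and of the silyl group.

6 to 4, 5 and carbon monoxide: both bonds to the ketone carbon are cut (aryl–CO and CO–alkyne). Three simple components replace the aldehyde, addition and oxidation sequence. The forward step needs CO insertion to outrun direct aryl–alkyne coupling.

4 to 3 to 2 to 1: the C5–I bond, then the O2–CH3 bond, then the O4–CH2Ph bond. C5 is the position para to OMe and ortho to OBn, so electrophilic iodination should go there. The two hydroxyls of 1 differ enough (one is chelated to the ester) to be alkylated in sequence.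

10 to 9 to 7 and 8: the O–Si bond, then the C–C bond between the acetyl carbon and the ketene acetal carbon. Both forward steps are standard enolate-type chemistry; the only demand is a base in the acylation so that the intermediate oxocarbenium ion is deprotonated instead of demethylated.

## Other disconnections considered

Alternative 1: The benzenoid ring of the isocoumarin is cut at C4a–C5 and C6–C7. This leads back to the 2-pyrone A1 (methyl 4-methoxy-6-methyl-2-oxo-2H-pyran-5-carboxylate) and the silyl ynol ether A2, in which ring A already hangs on the future bridge CH2. Forward, the two are heated: the nucleophilic alkyne carbon bearing the ring A benzyl group bonds to the ester-activated C6 of A1, the oxygen-bearing alkyne carbon bonds to C3, and the bridged adduct loses its lactone bridge by cycloreversion to give the hexasubstituted benzoate A3.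
- In its favour: one step sets all six substituents of the benzenoid ring, with the C6 oxygen (silyl) and C8 oxygen (methyl) already told apart. The bridge is at the CH2 level from the start. A3 carries the C4 carbon as a methyl group ortho to the ester, so the pyranone can be closed by lateral metalation and acetylation of a toluate.
- Where it is better than the chosen plan: it needs neither the reduction of ketone 13 nor the functionalisation of the hindered C–H bond of 17.
- Against it here: ring A is not made by the step. It must be brought in complete, so its 1,2,3,5 pattern with one methylated and one protected oxygen needs a synthesis of its own, which is what the union of 6 and 10 supplies in the chosen plan. A2 is a moisture-sensitive siloxyalkyne that would come from a homologation on that ring A unit. The cycloaddition needs prolonged heating at a pyrone terminus carrying a methyl group. The later lateral deprotonation of A3 competes with deprotonation of the doubly benzylic bridge CH2.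
- Comparison: both plans rest on a polarity-matched [4+2] cycloaddition followed by loss of a small molecule, so on reliability of regiochemistry they are equal. In step count the alternative is expected to be longer, because the prefabricated ring A, the siloxyalkyne and the pyrone all add steps before the fragments meet.

Alternative 2: The single bond C8a–C4a is cut, which unfolds the isocoumarin carbocycle into the open-chain dioxinone A4. A4 is a masked pentaketide carrying the ring A benzyl group on the carbon between its two chain ketones and a dioxolane on the terminal ketone. Forward, an amine base and then acid make the alpha carbon of the dioxinone add to the chain ketone that becomes C4a; dehydration and enolisation give the benzodioxinone A5.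
- In its favour: the route is biomimetic. The C8 oxygen (in the acetal) and the C6 hydroxyl (free) are differentiated by construction, which equals what steps 1 and 2 achieve in the chosen plan. The three-carbon unit of the pyranone is present as a masked 2-oxopropyl group, so the lactone closes later by acid-mediated enol lactonisation.
- Where it is better than the chosen plan: no C–H functionalisation is needed and the bridge never passes through a ketone.
- Against it here: A4 has four carbonyl-level carbons and three different acidic positions. The ring A benzyl group must be put on the carbon between the chain ketones by C-alkylation, where O-alkylation and double alkylation compete and the benzylic carbon is flanked by two ortho substituents. The aldol closure must win over oxygen cyclisation to pyranones and over thermal fragmentation of the dioxinone. Ring A again has to be made separately.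
- Comparison: the alternative relies on reversible carbonyl condensations with several competing pathways, the chosen plan on an irreversible cycloaddition–aromatisation with one. In step count, chain assembly, ring A synthesis and the steps after A5 (phenol protection, dioxinone opening, O-methylation, ketal removal, lactonisation, deprotection) are expected to exceed the twelve steps of the chosen route.

Alternative 3: The carbocycle is cut at C8a–C4a and C7–C6, giving methyl acetoacetate A6 and the alpha-benzylated crotonate A7 that carries ring A. Forward, an alkoxide base brings about Michael addition of A6 to the beta carbon of A7 (C8a–C4a) and then Claisen closure of the acetyl methyl onto the crotonate ester (C7–C6), giving the dioxocyclohexanecarboxylate A8 as a diastereomer mixture.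
- In its favour: the reagents are the cheapest of all the plans, no transition metal is needed, and the C4 carbon is in place as a methyl group for a later lateral-metalation route to the pyranone.
- Where it is better or equal: on cost and on avoiding the hindered C–H activation it is better than the chosen plan. The need to alkylate the two ring-B oxygens selectively is equal in both plans.
- Against it here: A7 is an alpha,beta-disubstituted acrylate with a bulky alpha-benzyl group, a poor Michael acceptor. A8 is not aromatic and must be dehydrogenated with halogen or metal oxidants that also threaten electron-rich ring A and the benzylic positions. The resulting dihydroxy ester still needs selective protection and methylation. The stereocentres of A8 are made only to be destroyed. Ring A again has to be made separately.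
- Comparison: condensation plus a separate oxidation gives less control than a cycloaddition that aromatises by itself. In step count the alternative is expected to be the longest of the four plans.

Key step: step 7

Remark on the chemistry: the target has no stereocentre; carbinol 14 forms as a racemate and its stereocentre is removed in the same step, so no SMILES below carries a stereodescriptor.

## Route

Step 1
Reactants: 1 methyl 2,4-dihydroxybenzoate
Product: 2 methyl 4-(benzyloxy)-2-hydroxybenzoate
Conditions: BnBr (1.05 equiv), K2CO3, acetone, reflux
Reagents that add atoms: benzyl bromide, BrCc1ccccc1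
Why: Williamson etherification; the C2 hydroxyl is hydrogen-bonded to the ester carbonyl and is less acidic and less nucleophilic than the C4 hydroxyl, so one equivalent of halide with a weak base should alkylate O4 selectively.

Step 2
Reactants: 2 methyl 4-(benzyloxy)-2-hydroxybenzoate
Product: 3 methyl 4-(benzyloxy)-2-methoxybenzoate
Conditions: MeI, K2CO3, DMF, 50 °C
Reagents that add atoms: iodomethane, CI
Why: Williamson O-methylation of the remaining chelated phenol under slightly more forcing conditions; no other nucleophilic site is present.

Step 3
Reactants: 3 methyl 4-(benzyloxy)-2-methoxybenzoate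
Product: 4 methyl 4-(benzyloxy)-5-iodo-2-methoxybenzoate
Conditions: NIS, TFA (cat.), MeCN, rt
Reagents that add atoms: N-iodosuccinimide, O=C1CCC(=O)N1I
Why: Electrophilic aromatic iodination; C5 is para to the methoxy group, ortho to the benzyloxy group and meta to the ester, and is less hindered than C3, which lies between the two alkoxy groups.

Step 4
Reactants: 4 methyl 4-(benzyloxy)-5-iodo-2-methoxybenzoate; 5 3-methoxyprop-1-yne
Product: 6 methyl 4-(benzyloxy)-2-methoxy-5-(4-methoxybut-2-ynoyl)benzoate
Conditions: CO (1 atm), PdCl2(PPh3)2 (cat.), Et3N, THF, rt to 50 °C
Reagents that add atoms: carbon monoxide, [C-]#[O+]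
Why: Carbonylative Sonogashira coupling: oxidative addition of the aryl iodide to zerovalent palladium, CO insertion to the aroylpalladium species (fast for an electron-rich aryl group), amine-assisted alkynylation and reductive elimination. Copper is left out to hold back the direct coupling without CO, and a tertiary amine is used so that no N–H adds to the ynone.

Step 5
Reactants: 7 1,1-dimethoxyethene; 8 acetyl chloride
Product: 9 4,4-dimethoxybut-3-en-2-one
Conditions: Et3N, Et2O, 0 °C to rt
Reagents that add atoms: none
Why: C-acylation of a ketene acetal by an acid chloride; the amine deprotonates the intermediate dimethoxycarbenium ion to the acyl ketene acetal before chloride can demethylate it.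

Step 6
Reactants: 9 4,4-dimethoxybut-3-en-2-one
Product: 10 1,1-dimethoxy-3-(trimethylsilyloxy)buta-1,3-diene
Conditions: TMSCl, Et3N, ZnCl2 (cat.), toluene, 40 °C
Reagents that add atoms: chlorotrimethylsilane, C[Si](C)(C)Cl
Why: Silyl enol ether formation by amine/ZnCl2-assisted enolisation and O-silylation of the methyl ketone, the only enolisable position; the diene is distilled and used at once because it hydrolyses readily.

Step 7
Reactants: 6 methyl 4-(benzyloxy)-2-methoxy-5-(4-methoxybut-2-ynoyl)benzoate; 10 1,1-dimethoxy-3-(trimethylsilyloxy)buta-1,3-diene
Product: 13 methyl 4-(benzyloxy)-5-[4-hydroxy-2-methoxy-6-(methoxymethyl)benzoyl]-2-methoxybenzoate, via cyclohexadiene cycloadduct 11 (not isolated), via aryl trimethylsilyl ether 12 (not isolated)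
Conditions: 10 (2.5 equiv), toluene, 80 °C; then 1 M HCl, THF, rt
Reagents that add atoms: none
Why: The electron-rich diene and the ynone combine in a normal-electron-demand Diels–Alder reaction that is strongly asynchronous and can equally be read as a Mukaiyama–Michael addition followed at once by ring closure: the CH2 terminus of the silyl enol ether attacks the beta carbon of the ynone (A3–A2) and the ketene acetal carbon bonds to the alpha carbon (A6–A1). The closest known reaction type is the cycloaddition of this same diene with acetylenic esters and ketones, which gives 4-hydroxy-2-methoxyaryl carbonyl compounds. Ring A closes in one intermolecular [4+2] event as the cyclohexa-1,4-diene 11, whose ketal carbon then loses methanol to give the aromatic silyl ether 12, and dilute acid frees the A4 phenol. No stereocentre is formed. The selectivity needed is regiochemical and is secured by matched polarisation: the beta carbon of the ynone is its electrophilic end and the silyl enol ether terminus is the nucleophilic end of the diene, so the methoxy group lands at A6 next to the ketone, the hydroxyl at A4 para to it and the methoxymethyl group at A2. The alkyne is the only dienophile in 6; the ester and aryl ethers are inert, and the ketone carbonyl, shielded by the ortho benzyloxy group, is a poor heterodienophile without a Lewis acid.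

Step 8
Reactants: 13 methyl 4-(benzyloxy)-5-[4-hydroxy-2-methoxy-6-(methoxymethyl)benzoyl]-2-methoxybenzoate
Product: 15 methyl 4-(benzyloxy)-5-[4-hydroxy-2-methoxy-6-(methoxymethyl)benzyl]-2-methoxybenzoate, via diaryl carbinol 14 (not isolated)
Conditions: Et3SiH (4 equiv), TFA (10 equiv), CH2Cl2, 0 °C to rt
Reagents that add atoms: none
Why: Ionic hydrogenation: the protonated electron-rich diaryl ketone takes hydride from the silane to give carbinol 14, which ionises at once to the diarylmethyl cation (the O-protonated para-quinone methide of ring A) and takes a second hydride. The methyl ester, the aryl benzyl ether (short exposure, no heating) and the methoxymethyl group (meta to both ring A oxygens, so not ionisable) should survive.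

Step 9
Reactants: 15 methyl 4-(benzyloxy)-5-[4-hydroxy-2-methoxy-6-(methoxymethyl)benzyl]-2-methoxybenzoate
Product: 16 methyl 4-(benzyloxy)-5-[4-(benzyloxy)-2-methoxy-6-(methoxymethyl)benzyl]-2-methoxybenzoate
Conditions: BnBr, K2CO3, DMF, rt
Reagents that add atoms: benzyl bromide, BrCc1ccccc1
Why: Williamson etherification of the only free phenol; the benzyl ether shields A4–OH from acetylation by the enol ester and from the copper oxidant of step 11 and leaves with the C6 benzyl group at the end.

Step 10
Reactants: 16 methyl 4-(benzyloxy)-5-[4-(benzyloxy)-2-methoxy-6-(methoxymethyl)benzyl]-2-methoxybenzoate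
Product: 17 4-(benzyloxy)-5-[4-(benzyloxy)-2-methoxy-6-(methoxymethyl)benzyl]-2-methoxybenzoic acid
Conditions: NaOH, MeOH/THF/H2O, 65 °C; then 1 M HCl to pH 3
Reagents that add atoms: sodium hydroxide, [Na+].[OH-]
Why: Saponification of the methyl benzoate; the ester is electron-rich and ortho-substituted and so needs heat, but all ethers are stable to hydroxide and the brief cold acidification does not affect them.

Step 11
Reactants: 17 4-(benzyloxy)-5-[4-(benzyloxy)-2-methoxy-6-(methoxymethyl)benzyl]-2-methoxybenzoic acid; 18 prop-1-en-2-yl acetate
Product: 19 6-(benzyloxy)-5-[4-(benzyloxy)-2-methoxy-6-(methoxymethyl)benzyl]-8-methoxy-3-methyl-1H-isochromen-1-one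
Conditions: 18 (4 equiv), [(C5Me5)RhCl2]2 (cat.), Cu(OAc)2·H2O (2.2 equiv), toluene, 110 °C
Reagents that add atoms: none
Why: Carboxylate-directed C–H activation and oxidative annulation catalysed by trivalent rhodium, with a geminally substituted enol ester as alkyne equivalent: rhodation occurs at C4a, the only free ortho position, the alkene inserts with its CH2 end on the arene, and C–O bond formation at the acetoxy-bearing carbon with loss of acetic acid gives the 3-methyl pyranone. Cu(OAc)2 returns monovalent rhodium to the trivalent state, and the regiochemistry (H at C4, methyl at C3) follows from the insertion sense of the enol ester.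

Step 12
Reactants: 19 6-(benzyloxy)-5-[4-(benzyloxy)-2-methoxy-6-(methoxymethyl)benzyl]-8-methoxy-3-methyl-1H-isochromen-1-one
Product: 20 6-hydroxy-5-[4-hydroxy-2-methoxy-6-(methoxymethyl)benzyl]-8-methoxy-3-methyl-1H-isochromen-1-one
Conditions: H2 (1 atm), 10% Pd/C, EtOAc, rt, stopped after uptake of 2 equiv
Reagents that add atoms: none
Why: Catalytic hydrogenolysis of two aryl benzyl ethers; these O–CH2Ph bonds should cleave much faster than the benzylic C–OMe bond of ring A is hydrogenolysed or the trisubstituted, conjugated C3=C4 bond of the enol lactone is saturated, hence the neutral solvent, low pressure and monitored hydrogen uptake.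

## Compound list

1 | methyl 2,4-dihydroxybenzoate | COC(=O)c1ccc(O)cc1O | starting material
2 | methyl 4-(benzyloxy)-2-hydroxybenzoate | COC(=O)c1ccc(OCc2ccccc2)cc1O | intermediate
3 | methyl 4-(benzyloxy)-2-methoxybenzoate | COC(=O)c1ccc(OCc2ccccc2)cc1OC | intermediate
4 | methyl 4-(benzyloxy)-5-iodo-2-methoxybenzoate | COC(=O)c1cc(I)c(OCc2ccccc2)cc1OC | intermediate
5 | 3-methoxyprop-1-yne | COCC#C | starting material
6 | methyl 4-(benzyloxy)-2-methoxy-5-(4-methoxybut-2-ynoyl)benzoate | COCC#CC(=O)c1cc(C(=O)OC)c(OC)cc1OCc1ccccc1 | intermediate
7 | 1,1-dimethoxyethene | COC(=C)OC | starting material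
8 | acetyl chloride | CC(=O)Cl | starting material
9 | 4,4-dimethoxybut-3-en-2-one | COC(OC)=CC(C)=O | intermediate
10 | 1,1-dimethoxy-3-(trimethylsilyloxy)buta-1,3-diene | COC(OC)=CC(=C)O[Si](C)(C)C | intermediate
11 | methyl 4-(benzyloxy)-5-{[6,6-dimethoxy-2-(methoxymethyl)-4-(trimethylsilyloxy)cyclohexa-1,4-dien-1-yl]carbonyl}-2-methoxybenzoate | COCC1=C(C(=O)c2cc(C(=O)OC)c(OC)cc2OCc2ccccc2)C(OC)(OC)C=C(O[Si](C)(C)C)C1 | intermediate (not isolated)
12 | methyl 4-(benzyloxy)-2-methoxy-5-[2-methoxy-6-(methoxymethyl)-4-(trimethylsilyloxy)benzoyl]benzoate | COCc1cc(O[Si](C)(C)C)cc(OC)c1C(=O)c1cc(C(=O)OC)c(OC)cc1OCc1ccccc1 | intermediate (not isolated)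
13 | methyl 4-(benzyloxy)-5-[4-hydroxy-2-methoxy-6-(methoxymethyl)benzoyl]-2-methoxybenzoate | COCc1cc(O)cc(OC)c1C(=O)c1cc(C(=O)OC)c(OC)cc1OCc1ccccc1 | intermediate
14 | methyl 4-(benzyloxy)-5-{hydroxy[4-hydroxy-2-methoxy-6-(methoxymethyl)phenyl]methyl}-2-methoxybenzoate (racemic) | COCc1cc(O)cc(OC)c1C(O)c1cc(C(=O)OC)c(OC)cc1OCc1ccccc1 | intermediate (not isolated)
15 | methyl 4-(benzyloxy)-5-[4-hydroxy-2-methoxy-6-(methoxymethyl)benzyl]-2-methoxybenzoate | COCc1cc(O)cc(OC)c1Cc1cc(C(=O)OC)c(OC)cc1OCc1ccccc1 | intermediate
16 | methyl 4-(benzyloxy)-5-[4-(benzyloxy)-2-methoxy-6-(methoxymethyl)benzyl]-2-methoxybenzoate | COCc1cc(OCc2ccccc2)cc(OC)c1Cc1cc(C(=O)OC)c(OC)cc1OCc1ccccc1 | intermediate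
17 | 4-(benzyloxy)-5-[4-(benzyloxy)-2-methoxy-6-(methoxymethyl)benzyl]-2-methoxybenzoic acid | COCc1cc(OCc2ccccc2)cc(OC)c1Cc1cc(C(=O)O)c(OC)cc1OCc1ccccc1 | intermediate
18 | prop-1-en-2-yl acetate (isopropenyl acetate) | CC(=C)OC(C)=O | starting material
19 | 6-(benzyloxy)-5-[4-(benzyloxy)-2-methoxy-6-(methoxymethyl)benzyl]-8-methoxy-3-methyl-1H-isochromen-1-one | COCc1cc(OCc2ccccc2)cc(OC)c1Cc1c(OCc2ccccc2)cc(OC)c2c(=O)oc(C)cc12 | intermediate
20 | 6-hydroxy-5-[4-hydroxy-2-methoxy-6-(methoxymethyl)benzyl]-8-methoxy-3-methyl-1H-isochromen-1-one | COCc1cc(O)cc(OC)c1Cc1c(O)cc(OC)c2c(=O)oc(C)cc12 | target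

## Step count and least certain steps

Total step count: 12. Longest linear sequence: 10 steps (steps 1, 2, 3, 4, 7, 8, 9, 10, 11, 12, from 1 to 20); steps 5 and 6 make the diene in a two-step side branch.

Step 7 (key step). The most likely failure is that the cycloaddition is slower than the thermal and hydrolytic decay of the diene, because the alkyne of 6 is disubstituted and its beta carbon carries the CH2OMe group. The other risk is aldol-type addition of the diene to the ketone carbonyl instead of the alkyne. The fallback keeps the same diene but uses it on an acetylenic ester, the dienophile class on which it is most familiar, and makes the aryl–CH bond afterwards with an arylmagnesium reagent. It sets out from 5, 10 and 4 and comes back at 16, so steps 8 and 9 are then not needed.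
- Deprotonation of 5 with n-BuLi and quenching with methyl chloroformate gives methyl 4-methoxybut-2-ynoate F1.
- Heating F1 with 10 gives the cycloadduct methyl 6,6-dimethoxy-2-(methoxymethyl)-4-(trimethylsilyloxy)cyclohexa-1,4-diene-1-carboxylate F2, which loses methanol to methyl 2-methoxy-6-(methoxymethyl)-4-(trimethylsilyloxy)benzoate F3 and on acidic work-up gives methyl 4-hydroxy-2-methoxy-6-(methoxymethyl)benzoate F4.
- Benzylation (BnBr, K2CO3) gives methyl 4-(benzyloxy)-2-methoxy-6-(methoxymethyl)benzoate F5, LiAlH4 gives [4-(benzyloxy)-2-methoxy-6-(methoxymethyl)phenyl]methanol F6, and MnO2 gives 4-(benzyloxy)-2-methoxy-6-(methoxymethyl)benzaldehyde F7.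
- Iodine–magnesium exchange of 4 with iPrMgCl·LiCl at −40 °C and addition to F7 gives racemic methyl 4-(benzyloxy)-5-{[4-(benzyloxy)-2-methoxy-6-(methoxymethyl)phenyl](hydroxy)methyl}-2-methoxybenzoate F8, which Et3SiH and TFA reduce to 16.

Step 11. The most likely failure is slow rhodation of the C4a–H bond, which is hemmed in by the carboxylate and the bulky C5 benzyl group; protodecarboxylation or oxidative degradation of the electron-rich rings by divalent copper at 110 °C could then take over. The fallback separates C–C from C–O bond formation and avoids the hot copper oxidant. It sets out from 17 and comes back at 19. Carboxylate-directed ortho-allylation with allyl acetate ([RuCl2(p-cymene)]2 cat., K3PO4, 50 °C) gives 4-(benzyloxy)-3-[4-(benzyloxy)-2-methoxy-6-(methoxymethyl)benzyl]-6-methoxy-2-(prop-2-en-1-yl)benzoic acid F9. Wacker-type oxidative lactonisation of F9 (PdCl2(MeCN)2 cat., benzoquinone, Na2CO3, THF, rt), with the double bond moving into the ring, gives 19.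

Step 4. The most likely failure is direct aryl–alkyne coupling without CO uptake, or conjugate addition of the amine to the product ynone. The fallback builds the ynone by the classical addition–oxidation sequence. It sets out from 4 and comes back at 6. Iodine–magnesium exchange with iPrMgCl·LiCl (THF, −40 °C) and quenching with DMF gives methyl 4-(benzyloxy)-5-formyl-2-methoxybenzoate F10. Addition of lithiated 5 (n-BuLi, THF, −78 °C) gives racemic methyl 4-(benzyloxy)-5-(1-hydroxy-4-methoxybut-2-yn-1-yl)-2-methoxybenzoate F11, and MnO2 in CH2Cl2 oxidises F11 to 6.

Step 8. The most likely failure is Friedel–Crafts capture of the diarylmethyl cation by ring A of a second molecule, leading to oligomers, or acid-mediated loss of the benzyl ether. The fallback works under basic conditions. It sets out from 13 and comes back at 15. Acetylation (Ac2O, pyridine) gives methyl 5-[4-(acetyloxy)-2-methoxy-6-(methoxymethyl)benzoyl]-4-(benzyloxy)-2-methoxybenzoate F12, whose ketone is no longer deactivated by a phenoxide. NaBH4 in aqueous THF reduces the ketone; the acetate is cleaved in the basic medium, the para-hydroxy carbinol loses hydroxide to the para-quinone methide, and borohydride reduces that to 15.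

Step 12. The most likely failure is over-reduction: saturation of C3=C4 or hydrogenolysis of the benzylic C–OMe bond once the benzyl ethers are gone. The fallback replaces hydrogenolysis by acidolysis. It sets out from 19 and comes back at 20: TFA with pentamethylbenzene as benzyl-cation scavenger at rt cleaves both aryl benzyl ethers and leaves the enol lactone, the C8 methoxy group and the CH2OMe group (not ionisable) alone. It makes no new compound (F0).

## Further compounds

F1 | step 7 | methyl 4-methoxybut-2-ynoate | COCC#CC(=O)OC
F2 | step 7 | methyl 6,6-dimethoxy-2-(methoxymethyl)-4-(trimethylsilyloxy)cyclohexa-1,4-diene-1-carboxylate | COCC1=C(C(=O)OC)C(OC)(OC)C=C(O[Si](C)(C)C)C1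
F3 | step 7 | methyl 2-methoxy-6-(methoxymethyl)-4-(trimethylsilyloxy)benzoate | COCc1cc(O[Si](C)(C)C)cc(OC)c1C(=O)OC
F4 | step 7 | methyl 4-hydroxy-2-methoxy-6-(methoxymethyl)benzoate | COCc1cc(O)cc(OC)c1C(=O)OC
F5 | step 7 | methyl 4-(benzyloxy)-2-methoxy-6-(methoxymethyl)benzoate | COCc1cc(OCc2ccccc2)cc(OC)c1C(=O)OC
F6 | step 7 | [4-(benzyloxy)-2-methoxy-6-(methoxymethyl)phenyl]methanol | COCc1cc(OCc2ccccc2)cc(OC)c1CO
F7 | step 7 | 4-(benzyloxy)-2-methoxy-6-(methoxymethyl)benzaldehyde | COCc1cc(OCc2ccccc2)cc(OC)c1C=O
F8 | step 7 | methyl 4-(benzyloxy)-5-{[4-(benzyloxy)-2-methoxy-6-(methoxymethyl)phenyl](hydroxy)methyl}-2-methoxybenzoate (racemic) | COCc1cc(OCc2ccccc2)cc(OC)c1C(O)c1cc(C(=O)OC)c(OC)cc1OCc1ccccc1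
F9 | step 11 | 4-(benzyloxy)-3-[4-(benzyloxy)-2-methoxy-6-(methoxymethyl)benzyl]-6-methoxy-2-(prop-2-en-1-yl)benzoic acid | COCc1cc(OCc2ccccc2)cc(OC)c1Cc1c(CC=C)c(C(=O)O)c(OC)cc1OCc1ccccc1
F10 | step 4 | methyl 4-(benzyloxy)-5-formyl-2-methoxybenzoate | COC(=O)c1cc(C=O)c(OCc2ccccc2)cc1OC
F11 | step 4 | methyl 4-(benzyloxy)-5-(1-hydroxy-4-methoxybut-2-yn-1-yl)-2-methoxybenzoate (racemic) | COCC#CC(O)c1cc(C(=O)OC)c(OC)cc1OCc1ccccc1
F12 | step 8 | methyl 5-[4-(acetyloxy)-2-methoxy-6-(methoxymethyl)benzoyl]-4-(benzyloxy)-2-methoxybenzoate | COCc1cc(OC(C)=O)cc(OC)c1C(=O)c1cc(C(=O)OC)c(OC)cc1OCc1ccccc1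
F0 | step 12 | none | none
A1 | alternative 1 | methyl 4-methoxy-6-methyl-2-oxo-2H-pyran-5-carboxylate | COC(=O)C1=C(C)OC(=O)C=C1OC
A2 | alternative 1 | 1-(benzyloxy)-3-methoxy-5-(methoxymethyl)-4-[3-(triisopropylsilyloxy)prop-2-yn-1-yl]benzene | COCc1cc(OCc2ccccc2)cc(OC)c1CC#CO[Si](C(C)C)(C(C)C)C(C)C
A3 | alternative 1 | methyl 3-[4-(benzyloxy)-2-methoxy-6-(methoxymethyl)benzyl]-6-methoxy-2-methyl-4-(triisopropylsilyloxy)benzoate | COC(=O)c1c(OC)cc(O[Si](C(C)C)(C(C)C)C(C)C)c(Cc2c(COC)cc(OCc3ccccc3)cc2OC)c1C
A4 | alternative 2 | 6-{3-[4-(benzyloxy)-2-methoxy-6-(methoxymethyl)benzyl]-5-(2-methyl-1,3-dioxolan-2-yl)-2,4-dioxopentyl}-2,2-dimethyl-4H-1,3-dioxin-4-one | CC1(C)OC(=O)C=C(CC(=O)C(Cc2c(COC)cc(OCc3ccccc3)cc2OC)C(=O)CC2(C)OCCO2)O1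
A5 | alternative 2 | 6-[4-(benzyloxy)-2-methoxy-6-(methoxymethyl)benzyl]-7-hydroxy-2,2-dimethyl-5-[(2-methyl-1,3-dioxolan-2-yl)methyl]-4H-1,3-benzodioxin-4-one | CC1(C)OC(=O)c2c(O1)cc(O)c(Cc3c(COC)cc(OCc4ccccc4)cc3OC)c2CC1(C)OCCO1
A6 | alternative 3 | methyl acetoacetate | COC(=O)CC(C)=O
A7 | alternative 3 | methyl (E)-2-[4-(benzyloxy)-2-methoxy-6-(methoxymethyl)benzyl]but-2-enoate | COC(=O)/C(Cc1c(COC)cc(OCc2ccccc2)cc1OC)=C/C
A8 | alternative 3 | methyl 3-[4-(benzyloxy)-2-methoxy-6-(methoxymethyl)benzyl]-2-methyl-4,6-dioxocyclohexane-1-carboxylate (mixture of diastereomers) | COC(=O)C1C(C)C(Cc2c(COC)cc(OCc3ccccc3)cc2OC)C(=O)CC1=O
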